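**Plan**
Core numbering is that of chromene: O1, C2, C3, C4, C4a, C5–C8, C8a; ring A is the carbocycle, ring B the dihydropyranone.
Cuts, in retrosynthetic order: C8–CH(Ph) (with a temporary enol-lactone to O7); C8–C8a (ring A); O1–C8a and C4a–C8a (one-carbon linchpin from CS2); C4a–C5 (aldol, then oxidation); C6–prenyl and C6–CH2(cyclobutyl) (two acetoacetate alkylations).
Forward: verbenone → iodide 6 → quaternary keto ester 13 → keto aldehyde 15; Evans aldol → ketone 21; 15 + 21 → triketone 23 → ketene dithioacetal 24 → ring B (26) → ring A (27) → side chain (30).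
Enabling feature: C8a carries O1, C4a and C8, so it is a carbonic-acid-level carbon between two carbon nucleophiles. In 26 it is the MeS-bearing β-carbon of a vinylogous thioester in ring B, six atoms from the C7 acetyl methyl (future C8); C6 is quaternary, so no enolate can form between C5 and C7. O1 is already on C8a when ring A closes, so the chromanone fusion cannot form the other way round.
Stereochemistry: cyclobutane from (1S)-(−)-verbenone; cis C2/C3 from an Evans syn-aldol; C6 from a valine-derived chiral enamine alkylation; the benzylic carbon from a chiral N-heterocyclic carbene.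

Key step: step 19

Abbreviations in names: Cbm = [(1R,3S)-2,2-dimethyl-3-(prop-1-en-2-yl)cyclobutyl]methyl; TBS = tert-butyldimethylsilyl.
Assumption: in the reagent-controlled step 8 the sense of induction is taken as drawn; should the opposite face react, the mirror-image controller (tert-butyl D-valinate) is used. In step 20 the face is chosen by the enantiomer of the triazolium salt.

Step 1
Reactants: 1 (1S)-(−)-verbenone
Product: 2 (1S,3R)-3-acetyl-2,2-dimethylcyclobutane-1-carboxylic acid
Conditions: RuCl3·xH2O (2 mol %), NaIO4, CCl4/MeCN/H2O, rt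
Reagents that add atoms: sodium periodate, [Na+].[O-]I(=O)(=O)=O; water, O
Why: Oxidative cleavage of the enone C3=C4 bond by RuO4 formed in situ, with loss of C3 as CO2 from the intermediate α-keto acid, leaves both ring stereocentres untouched, so the cis relationship and absolute configuration come from the terpene.

Step 2
Reactants: 2 (1S,3R)-3-acetyl-2,2-dimethylcyclobutane-1-carboxylic acid
Product: 3 methyl (1S,3R)-3-acetyl-2,2-dimethylcyclobutane-1-carboxylate
Conditions: MeI, KHCO3, DMF, rt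
Reagents that add atoms: iodomethane, CI
Why: SN2 O-alkylation of the carboxylate with a base too weak to epimerise the centre next to the acetyl group.

Step 3
Reactants: 3 methyl (1S,3R)-3-acetyl-2,2-dimethylcyclobutane-1-carboxylate
Product: 4 methyl (1S,3S)-2,2-dimethyl-3-(prop-1-en-2-yl)cyclobutane-1-carboxylate
Conditions: Ph3PCH3Br, KOtBu (slight deficit), THF, 0 °C to rt
Reagents that add atoms: methyltriphenylphosphonium bromide, C[P+](c1ccccc1)(c1ccccc1)c1ccccc1.[Br-]
Why: Wittig methylenation of the methyl ketone is faster than enolisation toward the hindered ring CH, so the isopropenyl group should form with the cis geometry kept.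

Step 4
Reactants: 4 methyl (1S,3S)-2,2-dimethyl-3-(prop-1-en-2-yl)cyclobutane-1-carboxylate
Product: 5 [(1S,3S)-2,2-dimethyl-3-(prop-1-en-2-yl)cyclobutyl]methanol
Conditions: LiAlH4, Et2O, 0 °C
Reagents that add atoms: none
Why: Hydride reduction of the ester to the primary alcohol; the isolated alkene is inert.

Step 5
Reactants: 5 [(1S,3S)-2,2-dimethyl-3-(prop-1-en-2-yl)cyclobutyl]methanol
Product: 6 (1S,3S)-1-(iodomethyl)-2,2-dimethyl-3-(prop-1-en-2-yl)cyclobutane
Conditions: I2, PPh3, imidazole, CH2Cl2, 0 °C to rt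
Reagents that add atoms: iodine, II
Why: Appel-type iodination through the alkoxyphosphonium salt is an SN2 process under neutral conditions, so no cation forms next to the strained ring.

Step 6
Reactants: 6 (1S,3S)-1-(iodomethyl)-2,2-dimethyl-3-(prop-1-en-2-yl)cyclobutane; 7 ethyl acetoacetate (excess)
Product: 8 ethyl 2-Cbm-3-oxobutanoate (both C2 epimers)
Conditions: NaH, DMF, 0 to 70 °C
Reagents that add atoms: none
Why: SN2 C-alkylation of the sodium acetoacetate enolate, where the excess enolate suppresses dialkylation and the new CH centre is of no consequence because it becomes planar in step 7.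

Step 7
Reactants: 8 ethyl 2-Cbm-3-oxobutanoate; 9 tert-butyl L-valinate
Product: 10 ethyl (2Z)-3-{[(2S)-1-tert-butoxy-3-methyl-1-oxobutan-2-yl]amino}-2-Cbm-but-2-enoate
Conditions: p-toluenesulfonic acid monohydrate (2 mol %), toluene, reflux, Dean–Stark
Reagents that add atoms: none
Why: Acid-catalysed condensation of the ketone with the amino ester gives the hydrogen-bonded (Z)-enamino ester, which installs the chiral controller.

Step 8
Reactants: 10 ethyl (2Z)-3-{[(2S)-1-tert-butoxy-3-methyl-1-oxobutan-2-yl]amino}-2-Cbm-but-2-enoate; 11 prenyl bromide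
Product: 13 ethyl (2R)-2-acetyl-2-Cbm-5-methylhex-4-enoate, via C-prenylated imine 12 (not isolated)
Conditions: LiN(iPr)2, toluene, −78 °C; HMPA; 11, −78 to −40 °C; then 10% aq. citric acid, THF, rt
Reagents that add atoms: water, O
Why: Asymmetric alkylation of a lithiated chiral enamino ester: lithium is chelated by nitrogen and both ester carbonyls, the isopropyl group blocks one face, and SN2 attack on prenyl bromide should set the quaternary centre (future C6) before mild hydrolysis releases the keto ester and the valine ester.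

Step 9
Reactants: 13 ethyl (2R)-2-acetyl-2-Cbm-5-methylhex-4-enoate
Product: 14 (2S)-2-Cbm-2-(3-methylbut-2-en-1-yl)butane-1,3-diol (C3 epimers)
Conditions: LiAlH4, THF, 0 °C to rt
Reagents that add atoms: none
Why: Hydride reduction of both carbonyl groups removes the cleavage-prone quaternary β-keto ester and prepares the future C5 carbon for the aldehyde level; the new carbinol centre is removed in step 10.

Step 10
Reactants: 14 (2S)-2-Cbm-2-(3-methylbut-2-en-1-yl)butane-1,3-diol
Product: 15 (2S)-2-acetyl-2-Cbm-5-methylhex-4-enal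
Conditions: Dess–Martin periodinane (2.4 equiv), CH2Cl2, rt
Reagents that add atoms: none
Why: Dess–Martin oxidation of both alcohols gives a β-keto aldehyde that cannot enolise at the quaternary carbon; its aldehyde is the future C5 and its acetyl group the future C7–C8.

Step 11
Reactants: 16 (4S)-4-benzyl-3-propanoyl-1,3-oxazolidin-2-one; 17 acetaldehyde
Product: 18 (4S)-4-benzyl-3-[(2S,3R)-3-hydroxy-2-methylbutanoyl]-1,3-oxazolidin-2-one
Conditions: Bu2BOTf, iPr2NEt, CH2Cl2, −78 to 0 °C; then pH 7 buffer, MeOH, 30% H2O2, 0 °C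
Reagents that add atoms: none
Why: Evans syn-aldol: the (Z)-boron enolate reacts through a closed chair transition state on the face away from the benzyl group, which should set both centres (future C3 and C2) as (2S,3R).

Step 12
Reactants: 18 (4S)-4-benzyl-3-[(2S,3R)-3-hydroxy-2-methylbutanoyl]-1,3-oxazolidin-2-one
Product: 19 (2S,3R)-3-hydroxy-N-methoxy-N,2-dimethylbutanamide
Conditions: MeNHOMe·HCl, AlMe3, THF, −10 to 0 °C; aq. Rochelle salt
Reagents that add atoms: N,O-dimethylhydroxylamine hydrochloride, CNOC.Cl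
Why: Weinreb transamidation by the aluminium amide, assisted by the free β-hydroxyl, cleaves the auxiliary without touching the α-centre.

Step 13
Reactants: 19 (2S,3R)-3-hydroxy-N-methoxy-N,2-dimethylbutanamide
Product: 20 (2S,3R)-3-[(tert-butyldimethylsilyl)oxy]-N-methoxy-N,2-dimethylbutanamide
Conditions: TBSCl, imidazole, DMF, rt
Reagents that add atoms: tert-butyldimethylsilyl chloride, CC(C)(C)[Si](C)(C)Cl
Why: Silylation protects the secondary alcohol from the later oxidation and from retro-aldol cleavage.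

Step 14
Reactants: 20 (2S,3R)-3-[(tert-butyldimethylsilyl)oxy]-N-methoxy-N,2-dimethylbutanamide
Product: 21 (3S,4R)-4-[(tert-butyldimethylsilyl)oxy]-3-methylpentan-2-one
Conditions: MeMgBr, THF, 0 °C
Reagents that add atoms: methylmagnesium bromide, C[Mg]Br
Why: Grignard addition to the Weinreb amide stops at the chelated tetrahedral intermediate and gives the methyl ketone on work-up.

Step 15
Reactants: 21 (3S,4R)-4-[(tert-butyldimethylsilyl)oxy]-3-methylpentan-2-one; 15 (2S)-2-acetyl-2-Cbm-5-methylhex-4-enal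
Product: 22 (2R,3S,7S)-7-acetyl-2-[(tert-butyldimethylsilyl)oxy]-7-Cbm-6-hydroxy-3,10-dimethylundec-9-en-4-one (C6 epimers)
Conditions: 21, LiN(iPr)2, THF, −78 °C; then 15; AcOH quench at −78 °C
Reagents that add atoms: none
Why: Aldol addition of the kinetic methyl-side lithium enolate to the aldehyde, which is far more electrophilic than the hindered acetyl group, forms the C4a–C5 bond; the cold quench prevents retro-aldol and the new carbinol centre is removed in step 16.

Step 16
Reactants: 22 (2R,3S,7S)-7-acetyl-2-[(tert-butyldimethylsilyl)oxy]-7-Cbm-6-hydroxy-3,10-dimethylundec-9-en-4-one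
Product: 23 (2R,3S,7R)-7-acetyl-2-[(tert-butyldimethylsilyl)oxy]-7-Cbm-3,10-dimethylundec-9-ene-4,6-dione
Conditions: Dess–Martin periodinane (1.3 equiv), CH2Cl2, 0 °C to rt
Reagents that add atoms: none
Why: Dess–Martin oxidation of the β-hydroxy ketone gives the enolised 1,3-diketone, whose central CH2 (future C4a) is now the most acidic carbon of the molecule.

Step 17
Reactants: 23 (2R,3S,7R)-7-acetyl-2-[(tert-butyldimethylsilyl)oxy]-7-Cbm-3,10-dimethylundec-9-ene-4,6-dione
Product: 24 (2R,3S,7R)-7-acetyl-5-[bis(methylsulfanyl)methylidene]-2-[(tert-butyldimethylsilyl)oxy]-7-Cbm-3,10-dimethylundec-9-ene-4,6-dione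
Conditions: K2CO3, CS2, DMF, 0 °C; then MeI, 0 °C to rt
Reagents that add atoms: carbon disulfide, S=C=S; iodomethane, CI
Why: Addition of the diketone enolate to CS2 and double S-methylation (α-oxo ketene dithioacetal formation) installs the future C8a at the carbonic-acid oxidation level with two leaving groups.

Step 18
Reactants: 24 (2R,3S,7R)-7-acetyl-5-[bis(methylsulfanyl)methylidene]-2-[(tert-butyldimethylsilyl)oxy]-7-Cbm-3,10-dimethylundec-9-ene-4,6-dione
Product: 26 (3R)-3-Cbm-3-{[(2R,3S)-2,3-dimethyl-6-(methylsulfanyl)-4-oxo-3,4-dihydro-2H-pyran-5-yl]carbonyl}-6-methylhept-5-en-2-one, via hydroxy ketene dithioacetal 25 (not isolated)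
Conditions: Bu4NF (1.1 equiv), THF, −20 to 0 °C; then AcOH (1.1 equiv)
Reagents that add atoms: none
Why: Fluoride desilylation frees the alkoxide, which displaces one MeS group by intramolecular addition–elimination (vinylic substitution) and closes ring B with O1 on the future C8a, the fast six-membered closure being expected to outrun retro-aldol or epimerisation at C3.

Step 19
Reactants: 26 (3R)-3-Cbm-3-{[(2R,3S)-2,3-dimethyl-6-(methylsulfanyl)-4-oxo-3,4-dihydro-2H-pyran-5-yl]carbonyl}-6-methylhept-5-en-2-one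
Product: 27 (2R,3S,6R)-6-Cbm-4-hydroxy-2,3-dimethyl-6-(3-methylbut-2-en-1-yl)-2,3-dihydro-5H-chromene-5,7(6H)-dione
Conditions: LiN(SiMe3)2 (2.2 equiv), THF, −78 to 0 °C; then AcOH
Reagents that add atoms: none
Why: Kinetic deprotonation of the C7 acetyl methyl (the only unhindered acidic C–H, since C6 is quaternary and H-3 is a shielded methine next to an electron-rich vinylogous-thioester carbonyl) gives a lithium enolate that adds in conjugate fashion to C8a of the doubly acyl-activated ketene S,O-acetal, and loss of methanethiolate followed by deprotonation of the new vinylogous acid makes the closure irreversible. The closest known reaction type is the addition–elimination of ketone enolates on α-oxo ketene dithioacetals and 2-(methylsulfanyl)-4-pyranones, the chemical counterpart of the Claisen closure that forms phloroglucinol rings from polyketides. Ring A closes in a 6-(enolendo)-endo-trig mode, the C4a=C8a bond lying inside the new six-membered ring. No stereocentre is created, and C2, C3 and C6 are spectators. The step needs site selectivity (methyl against H-3 enolisation, which would epimerise C3 or open ring B by retro-oxa-Michael reaction) and chemoselectivity (C8a against the C4 carbonyl); the first should be secured by low temperature and the hindered amide base, the second by the reversibility of the aldol pathway against the irreversible loss of MeS−. Because O1 already sits on C8a, the chromanone fusion can only arise in the required sense.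

Step 20
Reactants: 27 (2R,3S,6R)-6-Cbm-4-hydroxy-2,3-dimethyl-6-(3-methylbut-2-en-1-yl)-2,3-dihydro-5H-chromene-5,7(6H)-dione; 28 (E)-cinnamaldehyde
Product: 30 (3S)-3-[(2R,3S,6R)-6-Cbm-4-hydroxy-2,3-dimethyl-6-(3-methylbut-2-en-1-yl)-5,7-dioxo-3,5,6,7-tetrahydro-2H-chromen-8-yl]-3-phenylpropanoic acid (target CNP0328119.1), via enol lactone 29 (not isolated)
Conditions: cis-2-mesityl-5a,10b-dihydro-4H,6H-indeno[2,1-b][1,2,4]triazolo[4,3-d][1,4]oxazin-2-ium chloride (C21H22ClN3O, 10 mol %) of the appropriate handedness for the (S) benzylic centre, 1,8-diazabicyclo[5.4.0]undec-7-ene, 3,3',5,5'-tetra-tert-butyl-4,4'-diphenoquinone (1.2 equiv), THF, 4 Å sieves, rt; then LiOH, THF/H2O, 0 °C; then 1 M HCl to pH 3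
Reagents that add atoms: lithium hydroxide, [Li+].[OH-]
Why: Oxidative N-heterocyclic carbene catalysis turns the enal into an α,β-unsaturated acyl azolium, C8 of the deprotonated triketone (its only free nucleophilic carbon) adds to the β-carbon on the face left open by the aminoindanol-derived catalyst so that the benzylic centre should be set under catalyst control, O7 acylation closes the enol lactone and releases the carbene, and hydrolysis in the same flask frees the acid.

**Compound list**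
1 | (1S,5S)-4,6,6-trimethylbicyclo[3.1.1]hept-3-en-2-one, (1S)-(−)-verbenone | CC1=CC(=O)[C@H]2C[C@@H]1C2(C)C | starting material
2 | (1S,3R)-3-acetyl-2,2-dimethylcyclobutane-1-carboxylic acid | CC(=O)[C@@H]1C[C@H](C(=O)O)C1(C)C | intermediate
3 | methyl (1S,3R)-3-acetyl-2,2-dimethylcyclobutane-1-carboxylate | CC(=O)[C@@H]1C[C@H](C(=O)OC)C1(C)C | intermediate
4 | methyl (1S,3S)-2,2-dimethyl-3-(prop-1-en-2-yl)cyclobutane-1-carboxylate | C=C(C)[C@@H]1C[C@H](C(=O)OC)C1(C)C | intermediate
5 | [(1S,3S)-2,2-dimethyl-3-(prop-1-en-2-yl)cyclobutyl]methanol | C=C(C)[C@@H]1C[C@H](CO)C1(C)C | intermediate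
6 | (1S,3S)-1-(iodomethyl)-2,2-dimethyl-3-(prop-1-en-2-yl)cyclobutane | C=C(C)[C@@H]1C[C@H](CI)C1(C)C | intermediate
7 | ethyl acetoacetate | CCOC(=O)CC(C)=O | starting material
8 | ethyl 2-{[(1R,3S)-2,2-dimethyl-3-(prop-1-en-2-yl)cyclobutyl]methyl}-3-oxobutanoate (C2 epimers) | C=C(C)[C@@H]1C[C@H](CC(C(C)=O)C(=O)OCC)C1(C)C | intermediate
9 | tert-butyl L-valinate | CC(C)[C@H](N)C(=O)OC(C)(C)C | starting material
10 | ethyl (2Z)-3-{[(2S)-1-tert-butoxy-3-methyl-1-oxobutan-2-yl]amino}-2-{[(1R,3S)-2,2-dimethyl-3-(prop-1-en-2-yl)cyclobutyl]methyl}but-2-enoate | C=C(C)[C@@H]1C[C@H](C/C(C(=O)OCC)=C(\C)N[C@@H](C(C)C)C(=O)OC(C)(C)C)C1(C)C | intermediate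
11 | prenyl bromide (1-bromo-3-methylbut-2-ene) | CC(C)=CCBr | starting material
12 | C-prenylated imine: ethyl (2R)-2-{1-[(2S)-1-tert-butoxy-3-methyl-1-oxobutan-2-yl]iminoethyl}-2-{[(1R,3S)-2,2-dimethyl-3-(prop-1-en-2-yl)cyclobutyl]methyl}-5-methylhex-4-enoate | C=C(C)[C@@H]1C[C@H](C[C@@](C(C)=N[C@@H](C(C)C)C(=O)OC(C)(C)C)(CC=C(C)C)C(=O)OCC)C1(C)C | intermediate (not isolated)
13 | ethyl (2R)-2-acetyl-2-{[(1R,3S)-2,2-dimethyl-3-(prop-1-en-2-yl)cyclobutyl]methyl}-5-methylhex-4-enoate | C=C(C)[C@@H]1C[C@H](C[C@@](C(C)=O)(CC=C(C)C)C(=O)OCC)C1(C)C | intermediate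
14 | (2S)-2-{[(1R,3S)-2,2-dimethyl-3-(prop-1-en-2-yl)cyclobutyl]methyl}-2-(3-methylbut-2-en-1-yl)butane-1,3-diol (C3 epimers) | C=C(C)[C@@H]1C[C@H](C[C@@](C(C)O)(CC=C(C)C)CO)C1(C)C | intermediate
15 | (2S)-2-acetyl-2-{[(1R,3S)-2,2-dimethyl-3-(prop-1-en-2-yl)cyclobutyl]methyl}-5-methylhex-4-enal | C=C(C)[C@@H]1C[C@H](C[C@@](C(C)=O)(CC=C(C)C)C=O)C1(C)C | intermediate
16 | (4S)-4-benzyl-3-propanoyl-1,3-oxazolidin-2-one | CCC(=O)N1[C@@H](Cc2ccccc2)COC1=O | starting material
17 | acetaldehyde | CC=O | starting material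
18 | (4S)-4-benzyl-3-[(2S,3R)-3-hydroxy-2-methylbutanoyl]-1,3-oxazolidin-2-one | O=C([C@@H](C)[C@@H](C)O)N1[C@@H](Cc2ccccc2)COC1=O | intermediate
19 | (2S,3R)-3-hydroxy-N-methoxy-N,2-dimethylbutanamide | CON(C)C(=O)[C@@H](C)[C@@H](C)O | intermediate
20 | (2S,3R)-3-[(tert-butyldimethylsilyl)oxy]-N-methoxy-N,2-dimethylbutanamide | CON(C)C(=O)[C@@H](C)[C@@H](C)O[Si](C)(C)C(C)(C)C | intermediate
21 | (3S,4R)-4-[(tert-butyldimethylsilyl)oxy]-3-methylpentan-2-one | CC(=O)[C@@H](C)[C@@H](C)O[Si](C)(C)C(C)(C)C | intermediate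
22 | (2R,3S,7S)-7-acetyl-2-[(tert-butyldimethylsilyl)oxy]-7-{[(1R,3S)-2,2-dimethyl-3-(prop-1-en-2-yl)cyclobutyl]methyl}-6-hydroxy-3,10-dimethylundec-9-en-4-one (C6 epimers) | C=C(C)[C@@H]1C[C@H](C[C@@](C(C)=O)(CC=C(C)C)C(O)CC(=O)[C@@H](C)[C@@H](C)O[Si](C)(C)C(C)(C)C)C1(C)C | intermediate
23 | (2R,3S,7R)-7-acetyl-2-[(tert-butyldimethylsilyl)oxy]-7-{[(1R,3S)-2,2-dimethyl-3-(prop-1-en-2-yl)cyclobutyl]methyl}-3,10-dimethylundec-9-ene-4,6-dione (drawn as the triketone) | C=C(C)[C@@H]1C[C@H](C[C@@](C(C)=O)(CC=C(C)C)C(=O)CC(=O)[C@@H](C)[C@@H](C)O[Si](C)(C)C(C)(C)C)C1(C)C | intermediate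
24 | (2R,3S,7R)-7-acetyl-5-[bis(methylsulfanyl)methylidene]-2-[(tert-butyldimethylsilyl)oxy]-7-{[(1R,3S)-2,2-dimethyl-3-(prop-1-en-2-yl)cyclobutyl]methyl}-3,10-dimethylundec-9-ene-4,6-dione | C=C(C)[C@@H]1C[C@H](C[C@@](C(C)=O)(CC=C(C)C)C(=O)C(=C(SC)SC)C(=O)[C@@H](C)[C@@H](C)O[Si](C)(C)C(C)(C)C)C1(C)C | intermediate
25 | hydroxy ketene dithioacetal: (2R,3S,7R)-7-acetyl-5-[bis(methylsulfanyl)methylidene]-7-{[(1R,3S)-2,2-dimethyl-3-(prop-1-en-2-yl)cyclobutyl]methyl}-2-hydroxy-3,10-dimethylundec-9-ene-4,6-dione | C=C(C)[C@@H]1C[C@H](C[C@@](C(C)=O)(CC=C(C)C)C(=O)C(=C(SC)SC)C(=O)[C@@H](C)[C@@H](C)O)C1(C)C | intermediate (not isolated)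
26 | (3R)-3-{[(1R,3S)-2,2-dimethyl-3-(prop-1-en-2-yl)cyclobutyl]methyl}-3-{[(2R,3S)-2,3-dimethyl-6-(methylsulfanyl)-4-oxo-3,4-dihydro-2H-pyran-5-yl]carbonyl}-6-methylhept-5-en-2-one | C=C(C)[C@@H]1C[C@H](C[C@@](C(C)=O)(CC=C(C)C)C(=O)C2=C(SC)O[C@H](C)[C@H](C)C2=O)C1(C)C | intermediate
27 | (2R,3S,6R)-6-{[(1R,3S)-2,2-dimethyl-3-(prop-1-en-2-yl)cyclobutyl]methyl}-4-hydroxy-2,3-dimethyl-6-(3-methylbut-2-en-1-yl)-2,3-dihydro-5H-chromene-5,7(6H)-dione | C=C(C)[C@@H]1C[C@H](C[C@@]2(CC=C(C)C)C(=O)C3=C(O)[C@@H](C)[C@@H](C)OC3=CC2=O)C1(C)C | intermediate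
28 | (E)-cinnamaldehyde | O=C/C=C/c1ccccc1 | starting material
29 | enol lactone of 30: the carboxyl group esterified to O7, giving a (4S)-4-phenyl-3,4-dihydro-2H-pyran-2-one ring fused across C7=C8; C4 and C5 are ketones, C4a=C8a; core (2R,3S,6R) | C=C(C)[C@@H]1C[C@H](C[C@@]2(CC=C(C)C)C(=O)C3=C(O[C@H](C)[C@H](C)C3=O)C4=C2OC(=O)C[C@H]4c2ccccc2)C1(C)C | intermediate (not isolated)
30 | (3S)-3-[(2R,3S,6R)-6-{[(1R,3S)-2,2-dimethyl-3-(prop-1-en-2-yl)cyclobutyl]methyl}-4-hydroxy-2,3-dimethyl-6-(3-methylbut-2-en-1-yl)-5,7-dioxo-3,5,6,7-tetrahydro-2H-chromen-8-yl]-3-phenylpropanoic acid | C=C(C)[C@@H]1C[C@H](C[C@@]2(CC=C(C)C)C(=O)C3=C(O)[C@@H](C)[C@@H](C)OC3=C([C@@H](CC(=O)O)c3ccccc3)C2=O)C1(C)C | target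

**Totals**
Total step count: 20. Longest linear sequence: 16 steps (steps 1–10, then 15–20); steps 11–14 form the second branch.

**Steps most likely to fail, with fallbacks**

Step 8. The risk is poor facial selectivity in the enamine alkylation, because the α-substituent is much bulkier than in simple cases, or sluggish enamine formation in step 7. The fallback replaces the covalent controller by chiral ion-pair catalysis. It sets out from 6: alkylation of tert-butyl acetoacetate (NaH, DMF, 70 °C) should give tert-butyl 2-Cbm-3-oxobutanoate F1. Asymmetric phase-transfer prenylation of F1 with 11 should then give tert-butyl (2R)-2-acetyl-2-Cbm-5-methylhex-4-enoate F2. Conditions for this: (11bS)-4,4-dibutyl-2,6-bis(3,4,5-trifluorophenyl)-4,5-dihydro-3H-dinaphtho[2,1-c:1',2'-e]azepin-4-ium bromide (C42H36BrF6N, 2 mol %), CsOH·H2O, toluene, −40 °C. LiAlH4 reduction of F2 returns to the route at 14.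

Step 19. The risk is competing deprotonation at C3 of ring B, leading to epimerisation to the trans-dimethyl series or retro-oxa-Michael opening. Attack of the liberated thiolate or of the enolate on the C4 carbonyl is a further risk. The fallback moves the linchpin carbon to the formyl level so that ring A closes by a plain Michael addition followed by dehydrogenation. It sets out from 23: Me2NCH(OMe)2 (toluene, 60 °C) should give the enaminone (2R,3S,7R)-7-acetyl-2-[(tert-butyldimethylsilyl)oxy]-7-Cbm-5-[(dimethylamino)methylidene]-3,10-dimethylundec-9-ene-4,6-dione F3. Bu4NF then closes ring B with loss of dimethylamine to (3R)-3-Cbm-3-{[(2R,3S)-2,3-dimethyl-4-oxo-3,4-dihydro-2H-pyran-5-yl]carbonyl}-6-methylhept-5-en-2-one F4. LiN(SiMe3)2 (THF, −78 °C) closes ring A by 6-endo Michael addition to the 8,8a-dihydro derivative of 27 F5 (C8a epimers). Dehydrogenation with 2,3-dichloro-5,6-dicyano-1,4-benzoquinone (dioxane, rt) returns to the route at 27.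

Step 20. The risk is low facial discrimination or a slow conjugate addition of the hindered, strongly acidic C8 nucleophile to the acyl azolium. The fallback is a three-component condensation without a chiral catalyst, followed by separation. It sets out from 27: benzaldehyde and 2,2-dimethyl-1,3-dioxane-4,6-dione with L-proline (10 mol %) in MeCN (rt, then 70 °C) form 5-benzylidene-2,2-dimethyl-1,3-dioxane-4,6-dione F6 in the flask. C8 of 27 adds to F6 to give the Michael adduct F7. O7 acylation of F7 with loss of acetone and CO2 gives 29 together with its (4R) benzylic epimer F8, to be separated by chromatography. The fallback comes back to the route at 29, which is hydrolysed as in step 20.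

**Further compounds**
F1 | step 8 | tert-butyl 2-{[(1R,3S)-2,2-dimethyl-3-(prop-1-en-2-yl)cyclobutyl]methyl}-3-oxobutanoate (C2 epimers) | C=C(C)[C@@H]1C[C@H](CC(C(C)=O)C(=O)OC(C)(C)C)C1(C)C
F2 | step 8 | tert-butyl (2R)-2-acetyl-2-{[(1R,3S)-2,2-dimethyl-3-(prop-1-en-2-yl)cyclobutyl]methyl}-5-methylhex-4-enoate | C=C(C)[C@@H]1C[C@H](C[C@@](C(C)=O)(CC=C(C)C)C(=O)OC(C)(C)C)C1(C)C
F3 | step 19 | (2R,3S,7R)-7-acetyl-2-[(tert-butyldimethylsilyl)oxy]-7-{[(1R,3S)-2,2-dimethyl-3-(prop-1-en-2-yl)cyclobutyl]methyl}-5-[(dimethylamino)methylidene]-3,10-dimethylundec-9-ene-4,6-dione | C=C(C)[C@@H]1C[C@H](C[C@@](C(C)=O)(CC=C(C)C)C(=O)C(=CN(C)C)C(=O)[C@@H](C)[C@@H](C)O[Si](C)(C)C(C)(C)C)C1(C)C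
F4 | step 19 | (3R)-3-{[(1R,3S)-2,2-dimethyl-3-(prop-1-en-2-yl)cyclobutyl]methyl}-3-{[(2R,3S)-2,3-dimethyl-4-oxo-3,4-dihydro-2H-pyran-5-yl]carbonyl}-6-methylhept-5-en-2-one | C=C(C)[C@@H]1C[C@H](C[C@@](C(C)=O)(CC=C(C)C)C(=O)C2=CO[C@H](C)[C@H](C)C2=O)C1(C)C
F5 | step 19 | 8,8a-dihydro derivative of 27 (C8a epimers) | C=C(C)[C@@H]1C[C@H](C[C@@]2(CC=C(C)C)C(=O)C3=C(O)[C@@H](C)[C@@H](C)OC3CC2=O)C1(C)C
F6 | step 20 | 5-benzylidene-2,2-dimethyl-1,3-dioxane-4,6-dione | CC1(C)OC(=O)C(=Cc2ccccc2)C(=O)O1
F7 | step 20 | Michael adduct: 27 bearing at C8 a phenyl(2,2-dimethyl-4,6-dioxo-1,3-dioxan-5-yl)methyl group (benzylic epimers) | C=C(C)[C@@H]1C[C@H](C[C@@]2(CC=C(C)C)C(=O)C3=C(O)[C@@H](C)[C@@H](C)OC3=C(C(c3ccccc3)C3C(=O)OC(C)(C)OC3=O)C2=O)C1(C)C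
F8 | step 20 | (4R) benzylic epimer of enol lactone 29 | C=C(C)[C@@H]1C[C@H](C[C@@]2(CC=C(C)C)C(=O)C3=C(O[C@H](C)[C@H](C)C3=O)C4=C2OC(=O)C[C@@H]4c2ccccc2)C1(C)C
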